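Start at late times. With the whole charge of free monomer in chains and each initiator spent on a chain, the average length is one over the loading: 370 in noon, 100 in summer. Your job is to find how far each flask gets towards that by the end of the dose.

in all of them: free monomer 0.050 M (fed, over 3.0 min); transfer agent 0.500 mM; time 3.0 min

| charge | initiator |
|---|---|
| noon | 0.27 mol% |
| summer | 1 mol% |

    free monomer + initiator → living end + monomer in chains (k1 = 3.7 L mol⁻¹ s⁻¹)
    living end + free monomer → dead end (k2 = 0.083 L mol⁻¹ s⁻¹)
    free monomer + living end → monomer in chains + living end, rate k3*[living end]*[free monomer] (k3 = 150 L mol⁻¹ s⁻¹)
    free monomer → uncatalysed product (k4 = 0.0010 s⁻¹)
    living end + transfer agent → dead chain (k5 = 2.1 L mol⁻¹ s⁻¹)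

- which of the two ends with the longer chains by the average number of monomer units in a chain (chains begun, living or dead) ("neither" if they lie within 10%) (noon / summer / neither)
- average number of monomer units in a chain (chains begun, living or dead) at the end, noon
- average number of monomer units in a chain (chains begun, living or dead) at the end, summer

- the average divides the monomer in chains by the number of chains begun, living and dead together
- run time (noon): 3.0 min

Here is my ladder: first the rungs that lie inside the dose, then the losses beyond it. Once the initiator has become living ends, free monomer enters chains pseudo-first-order, with a half-life of 0.570 min in noon and 0.154 min in summer, shorter than the 3.0 min dose. So free monomer stands where use matches feed, at one over the product of the chain-growth constant, the living ends and the dosing time: 27.4% of the charge in noon, 7.41% in summer. Call this the standing share, the part of the charge left free while use matches the feed.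

At that level initiator has a half-life of 0.228 min in noon and 0.843 min in summer, again inside the dose, so I count its charge as chains begun. The losses in noon lie beyond the dose. A living end has a half-life of 11 min against transfer agent and 10.1 min against free monomer at the standing level, both longer than the dose. Free monomer has a half-life of 12 min by its uncatalysed step, also longer than the dose. A dead chain still counts as begun.

My length is therefore the ceiling times what the standing share leaves: 269 for noon, 92.6 for summer, with noon longer.

The forecast says noon, with 215 for noon and 92 for summer, holding that “the number of chains begun is set by the initiator charge”. Its noon length lies below mine.

The simulation gives noon, at 239 against 92.4. The loading is the main reason: summer at noon's loading gives 239 instead of 92.4. Noon ends with 31% of the charge free against a standing share of 27.4%, and summer with 9.0% against 7.41%. Give noon's recipe 0.20 M of free monomer with the loading held, and the standing share falls to 6.86%, which reckons a length of 345; that flask leaves 9.4% free and gives 330.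

The rate constants are those of an exercise; what happens was integrated by code.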